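(The data are calculated for substances that don't exist, and the scatter is random.)

The ratio of the mean rate over the first 8.00 min of the north-east run to its mean rate between 40.0 min and 120 min is 6.84, and we ask what this fall means for a flask with less partner.

- north-east: left-handed substrate 0.014 M; right-handed substrate 0.014 M; partner 0.056 M; free catalyst 70 µM; impurity 20 µM; run made earlier
- flask: left-handed substrate 0.014 M; partner 0.0280 M; free catalyst 70 µM; impurity 20 µM; right-handed substrate 0.014 M; time 6.0 h

- north-east (time / min: left-handed product / %, right-handed product / %, left-handed substrate / %): 8.00: 2.4, 0.2, 45.8; 15.0: 3.3, 0.6, 44.6; 25.0: 5.9, 0, 44.0; 40.0: 7.4, 0.4, 42.6; 60.0: 8.9, 2.1, 41.4; 120: 10.8, 0.8, 38.3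

(each reading ± 0.5 percentage points)

- free catalyst is single-handed; left-handed substrate and right-handed substrate are mirror images of each other, charged as a racemate, each of them at the stated concentration
- an excess is the difference of the two amounts in percent of their sum
- an excess is below zero if the other one leads

- excess of left-handed product over right-handed product in the product at 8.0 min
- excess of left-handed product over right-handed product in the product at 6.0 h
- part of the left-handed substrate and right-handed substrate charged together that has reacted at 6.0 h

We add the two products in each reading, which gives 2.60% at 8.00 min, 7.80% at 40.0 min and 11.6% at 120 min, each sum with a scatter of 0.71 percentage points.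

On the first rung of our ladder stands the product ratio, which shows at the first reading. Pooled over the readings, the selectivity gives an excess of 80.8%, and we take that for both times asked.

On the next rung the rate falls. We replace each stretch of the curve by its mean slope against the logarithm of time. This gives 3.2 points per factor e of time on the early stretch and 3.5 points on the late one. They differ by less than the 0.91 points scatter of such a slope, so the mean rate reads as falling roughly with one over the time.

On the last rung stands the substrate: at 120 min the north-east left-handed substrate still reads 76.6% of its charge.

We suppose that the partner consumes itself at second order. On that supposition, and with the catalyst and impurity charges equal, as they are in the north-east run and the flask, we let product follow exposure, the partner charge times the time, and 3.5 points is the gain in reacted share per factor e of exposure. For the flask at 6.0 h, measured against the last north-east reading: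

exposure ratio = [partner] × time, flask over north-east = 1.50

reacted = 11.6% + 3.5 points × ln(1.50) = 13.0%

The forecast stands at 82%, 81% and 7.5%, saying “assuming first order in partner with partner-independent deactivation, the plateau roughly halves to about 7%”, and on conversion it differs from our 13.0%.

The flask gives 80.9% at 8.0 min, 82.1% at 6.0 h, and 12.7% reacted.

    free catalyst + left-handed substrate ⇌ catalyst intermediate A (K = 294 L mol⁻¹, k = 1740 L mol⁻¹ min⁻¹)
    free catalyst + right-handed substrate ⇌ catalyst intermediate B (K = 59.4 L mol⁻¹, k = 10400 L mol⁻¹ min⁻¹)
    partner + catalyst intermediate A → free catalyst + left-handed product (k = 78.6 L mol⁻¹ min⁻¹)
    partner + catalyst intermediate B → free catalyst + right-handed product (k = 30.4 L mol⁻¹ min⁻¹)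
    2 partner → homo dimer (k = 1.16 L mol⁻¹ min⁻¹)
    free catalyst + impurity → spent catalyst (k = 6060 L mol⁻¹ min⁻¹)

At 6.00 h the flask holds 0.0119 M of homo dimer, and its partner stands at 2.3% of its charge, less than the 77% of its own charge that is left of the left-handed substrate. The neighbour flask with 0.0070 M of partner has 0.375 of the last north-east exposure, so 3.5 points per factor e puts it at 8.21%. That neighbour flask gave 7.19%.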